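The data are simulated with made-up constants.

The reading at 3.0 h lies 0.556 decades of time past the last point of the dusk run, which is this very flask followed so far, so I reckon in logarithms.

| flask | substrate | reagent | remark | time |
|---|---|---|---|---|
| dusk | 45 mM | 49.5 mM | the very flask that is asked about, followed so far |  |
| flask | 45 mM | 49.5 mM |  | 3.0 h |

dusk run (percent of the substrate charged)

| time / min | target / % | substrate / % |
|---|---|---|
| 5.00 | 0.2 | 90.9 |
| 15.0 | 1.3 | 82.8 |
| 25.0 | 1.1 | 78.7 |
| 40.0 | 1.3 | 76.8 |
| 50.0 | 2.6 | 76.0 |

(readings scatter by 0.5 percentage points)

- concentration of target at 3.0 h, in mM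
- concentration of substrate at 3.0 h, in mM

- steps thought possible: substrate + reagent <-> isomer of the product; substrate <-> tautomer; reagent + tautomer -> target; 2 reagent -> homo dimer

Setting the geometric mean of the last two target readings against that of the two before them gives 0.514. This is the time exponent of target, the decades of target gained per decade of time, or log-log slope, and it is loose, since each reading scatters by 0.5 percentage points. Carried to 3.0 h, it gives my own figure of 1.69 mM of target. The last two substrate readings differ by 0.8 points, so I hold substrate at 34.2 mM.

The forecast differs: 3.6 mM of target and 32 mM of substrate, with target on an exponent of 1, “so I leave it near linear”.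

The flask gives 0.875 mM of target, less than either figure, and 34.3 mM of substrate.

    substrate + reagent ⇌ isomer of the product (K = 140 /M, k = 0.520 /M/min)
    substrate ⇌ tautomer (K = 0.00810, k = 0.130 /min)
    reagent + tautomer → target (k = 3.60 /M/min)
    2 reagent → homo dimer (k = 1.70 /M/min)

Across the decade of time from 0.300 h to 3.0 h, target in this flask goes from 0.956% to 1.94%, an exponent of 0.308 over that stretch. At 3.0 h in this flask, reagent stands at 3.14% of its charge and homo dimer at 18.8 mM. Left until 8.0 h, the same flask should reach 1.45 mM of target on the exponent 0.514, starting from the result at 3.0 h. That flask holds 1.29 mM.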